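You put 3 questions to me, with your forecast as the hunch beside them, and I answered from the earlier runs.

| flask | E | X | remark | time | volume of the second phase over the first |
|---|---|---|---|---|---|
| Saturday's | 10 mM | 1 equiv | run made earlier |  |  |
| Friday's | 10 mM | 2.2 equiv | run made earlier |  |  |
| Wednesday's | 15 mM | 1.5 equiv | run made earlier |  |  |
| flask | 10 mM | 1.50 equiv |  | 10 min | 0.50 |

| Saturday's: time / min | Saturday's: Q / % | Friday's: time / min | Friday's: Q / % | Wednesday's: time / min | Wednesday's: Q / % |
|---|---|---|---|---|---|
| 0.667 | 0.6 | 2.00 | 7.5 | 1.00 | 3.1 |
| 1.33 | 2.0 | 4.00 | 12.1 | 3.00 | 10.1 |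
| 3.00 | 5.0 | 6.00 | 13.5 | 5.00 | 12.7 |
| 8.00 | 8.8 | 8.00 | 13.5 | 8.00 | 14.4 |

(readings scatter by 0.3 percentage points)

- in the second phase: X; everything else is in the first
- charges count per volume of the first phase; a concentration in a rate is the amount of a species over the volume of its own phase; every rate counts per litre of the first phase
- the numbers in the tables scatter by 0.3 percentage points (one standard deviation)
- the earlier runs hold the two phases in the same ratio of volumes as the flask asked about

- the Q standing at 10 min, as a percentage of the E charged
- the change that raises the amount of Q at 10 min, in percent of the E charged most ("none" if none brings more than 2 percentage points) (larch / oak / none)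
- amount of Q at 10 min, in percent of the E charged, after larch

- larch: doubling the amount of X, all else as stated
- oak: doubling the transfer coefficient of X, all else as stated

E was the limiting reagent of the flask by charge, yet Friday's Q read 13.5% at 6.00 min and 13.5% at 8.00 min, which left 86.5% of the E charged not standing as Q. Saturday's run had the same [E] and less X and read lower, so I compared the last readings of those two runs:

gain = (13.5% − 8.8%) / (2.2 equiv − 1 equiv) = 3.9 percentage points per equivalent

I called this the stall gain, the points of Q won per extra equivalent of X at equal [E]. It gave:

flask: 8.8% + 3.9 points × (1.50 equiv − 1 equiv) / 1 equiv = 10.8%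

larch: 16.6%

Both figures belong to 8.00 min, and larch lies beyond Friday's charge. Larch gained 5.8 points, more than the margin of 2 points, which ruled out "none" but not oak, for which the stall gain gives no figure. I chose larch as a judgement, with no reckoning for oak behind it.

Your forecast gave 11.2%, larch and 16.5%, and of the lag it said: “it is short, so oak should gain little by 10 min”.

The flask gave 11.9%, and larch gave 16.3%, adding 4.4 points against 1.8 points for oak. My figures from the stall gain of 3.9 points, which belong to 8.00 min, stood 1.1 points below the flask and 0.30 points above larch.

    E + D → Q (k = 0.250 /M/s)
    D ⇌ X, rate k2*([D] - [X]/K2) per volume of the first phase (partition coefficient = 1.90, kL = 0.00540 /s)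
    D + Q → L (k = 0.0930 /M/s)
    E ⇌ J (K = 8.70, k = 0.00880 /s)

Of the E charged, the flask held 77.4% as J at 10.0 min, against 11.9% as Q. At that time the forward rate of E into J exceeded that of E + D into Q by a factor of 5.3.

The data were computed on assumed constants; the scatter is artificial.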